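**Strategy.** The lower heterocycle (O1–C2–C3–C4–C4a–C8a) is closed last, at the bond C4–C4a. The precursor 11 is an open-chain aryl ether: the phloroglucinol ring that already carries the upper epicatechin unit is linked through O1 to a C2–C3 fragment of fixed configuration that ends in a diethyl acetal (the future C4). One Lewis-acid operation closes the ring by Friedel–Crafts attack of C4a on the acetal carbon and, because C4 is then benzylic to the 5,7,8a-trioxygenated ring A, ionises the remaining ethoxy group to an ortho-quinone-methide-type cation that a ketene acetal captures trans to the C3 hydroxyl, installing the acetic acid chain.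

Key step: step 9

Remark: compounds 2 and 13 are prepared here although both may be purchasable; the sense of induction in step 6 is assigned by analogy with indene and cis-β-methylstyrene and would be checked on the first batch.

Step 1
Reactants: 1 (−)-epicatechin
Product: 2 5,7,3′,4′-tetra-O-benzyl-(−)-epicatechin
Conditions: BnBr (4.4 equiv), K2CO3, DMF, 0 °C → rt
Reagents that add atoms: benzyl bromide, BrCc1ccccc1
Why: Williamson ether synthesis in which carbonate deprotonates only the four phenols, so the aliphatic 3-OH stays free and no stereocentre is touched.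

Step 2
Reactants: 2 5,7,3′,4′-tetra-O-benzyl-(−)-epicatechin
Product: 3 4β-(2-ethoxyethoxy)-5,7,3′,4′-tetra-O-benzylepicatechin
Conditions: DDQ (2 equiv), 2-ethoxyethanol (excess), CH2Cl2, rt
Reagents that add atoms: 2-ethoxyethanol, CCOCCO
Why: Benzylic oxidation with DDQ, in which hydride abstraction from C4 gives the flavan-4-yl cation stabilised by the 5,7-dioxygenated ring A and the alcohol adds anti to the quasi-axial 3-OH, so the new centre should be 4β (3,4-trans) as is usual for 2,3-cis flavan-3-ols.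

Step 3
Reactants: 3 4β-(2-ethoxyethoxy)-5,7,3′,4′-tetra-O-benzylepicatechin; 4 3,5-bis(benzyloxy)phenol (4 equiv)
Product: 5 4β-[2,4-bis(benzyloxy)-6-hydroxyphenyl]-5,7,3′,4′-tetra-O-benzylepicatechin
Conditions: TMSOTf (0.3 equiv), CH2Cl2, −78 °C
Reagents that add atoms: none
Why: Lewis-acid Friedel–Crafts arylation through the same flavan-4-yl cation, in which the phenol should attack with a carbon ortho to its hydroxyl (less hindered than the carbon between the two benzyloxy groups, as in known acid-catalysed C-alkylations of this phenol) and again anti to the 3-OH, giving the 4β-aryl product, while excess 4 suppresses double alkylation and self-condensation of 3.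

Step 4
Reactants: 6 1,2-bis(benzyloxy)-4-bromobenzene; 7 3,3-diethoxyprop-1-yne
Product: 8 1,2-bis(benzyloxy)-4-(3,3-diethoxyprop-1-yn-1-yl)benzene
Conditions: PdCl2(MeCN)2 (2 mol%), XPhos (6 mol%), Cs2CO3, MeCN, 80 °C
Reagents that add atoms: none
Why: Copper-free Sonogashira coupling in which the bulky biarylphosphine allows oxidative addition of the electron-rich aryl bromide, the acetal and benzyl ethers being inert to carbonate.

Step 5
Reactants: 8 1,2-bis(benzyloxy)-4-(3,3-diethoxyprop-1-yn-1-yl)benzene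
Product: 9 (Z)-1,2-bis(benzyloxy)-4-(3,3-diethoxyprop-1-en-1-yl)benzene
Conditions: H2 (1 atm), Pd/CaCO3 poisoned with Pb(OAc)2 (Lindlar catalyst), quinoline, EtOAc, rt
Reagents that add atoms: none
Why: Lindlar semihydrogenation, in which syn delivery of hydrogen on the poisoned palladium surface gives the Z alkene and leaves benzyl ethers and the acetal untouched.

Step 6
Reactants: 9 (Z)-1,2-bis(benzyloxy)-4-(3,3-diethoxyprop-1-en-1-yl)benzene
Product: 10 (2S,3S)-2-[3,4-bis(benzyloxy)phenyl]-3-(diethoxymethyl)oxirane (cis)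
Conditions: (S,S)-N,N′-bis(3,5-di-tert-butylsalicylidene)-1,2-cyclohexanediaminomanganese chloride (5 mol%), 4-phenylpyridine N-oxide, aq. NaOCl (pH 11.3), CH2Cl2, 0 °C
Reagents that add atoms: sodium hypochlorite, [Na+].[O-]Cl
Why: Jacobsen–Katsuki epoxidation, for which cis-β-substituted styrenes are the best substrate class: the chiral salen complex of trivalent manganese transfers oxygen to one face of the Z alkene, the (S,S) catalyst being chosen because it gives the (S) benzylic centre with indene and cis-β-methylstyrene, and the basic two-phase medium protects the acid-labile electron-rich oxirane.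

Step 7
Reactants: 5 4β-[2,4-bis(benzyloxy)-6-hydroxyphenyl]-5,7,3′,4′-tetra-O-benzylepicatechin; 10 (2S,3S)-2-[3,4-bis(benzyloxy)phenyl]-3-(diethoxymethyl)oxirane (1.5 equiv)
Product: 11 (1R,2S)-1-[3,4-bis(benzyloxy)phenyl]-1-{3,5-bis(benzyloxy)-2-[5,7,3′,4′-tetra-O-benzylepicatechin-4β-yl]phenoxy}-3,3-diethoxypropan-2-ol
Conditions: Cs2CO3 (0.3 equiv), DMF, 80 °C
Reagents that add atoms: none
Why: Base-mediated SN2 opening of the oxirane by the phenoxide of 5 at the benzylic carbon (the other carbon is hindered and deactivated by the adjacent acetal) with inversion, so that the cis-(2S,3S) epoxide should give the (1R,2S) ether alcohol that corresponds to the 2,3-cis relationship of the future ring; the alkoxide formed is reprotonated by 5, so carbonate is catalytic and the aliphatic 3-OH of the upper unit does not compete.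

Step 8
Reactants: 12 benzyl acetate
Product: 13 [1-(benzyloxy)ethenyl]oxy(tert-butyl)dimethylsilane
Conditions: LiN(iPr)2, THF, −78 °C; then TBSCl, DMPU, −78 °C → rt
Reagents that add atoms: tert-butyldimethylsilyl chloride, CC(C)(C)[Si](C)(C)Cl
Why: O-silylation of the lithium enolate of the acetate ester in the presence of DMPU gives the silyl ketene acetal.

Step 9
Reactants: 11 (1R,2S)-1-[3,4-bis(benzyloxy)phenyl]-1-{3,5-bis(benzyloxy)-2-[5,7,3′,4′-tetra-O-benzylepicatechin-4β-yl]phenoxy}-3,3-diethoxypropan-2-ol; 13 [1-(benzyloxy)ethenyl]oxy(tert-butyl)dimethylsilane (5 equiv)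
Product: 16 benzyl [octa-O-benzyl-epicatechin-(4β→8)-epicatechin-4β-yl]acetate, via 4-ethoxyflavan 14 (not isolated), via flavan-4-yl cation 15 (not isolated)
Conditions: BF3·OEt2 (4 equiv), CH2Cl2, −78 → −30 °C; then 13, −78 → −40 °C; aq. NaHCO3
Reagents that add atoms: none
Why: BF3 ionises the diethyl acetal to an oxocarbenium ion that is attacked by C4a, the only free position ortho to O1 on the phloroglucinol ring, in a 6-exo-trig Friedel–Crafts closure of ring C (bond C4–C4a) that gives the 4-ethoxyflavan-3-ol 14, the classical acid cyclisation of 3-aryloxypropanal acetals to 4-alkoxychromans. Because C4 is now benzylic to a ring carrying oxygen at C5, C7 and C8a, the remaining ethoxy group ionises to the cation 15 (an O-alkylated ortho-quinone methide, the same kind of species as in step 3), and the silyl ketene acetal 13 adds in a Mukaiyama-type substitution, the closest precedent being the Lewis-acid coupling of 4-alkoxyflavan-3-ols with π-nucleophiles. C2 and C3 are carried in from 11 unchanged, and the new C4 centre is set by the half-chair of the cation, in which the C2 aryl group is equatorial and the C3 oxygen quasi-axial, so the nucleophile should enter anti to the C3 oxygen and give the 3,4-trans (4β) ester. Regioselectivity of ring closure is secured by the tether (the other free arene position is meta to O1 and out of reach), and chemoselectivity (ring closure before C–C coupling, no Mukaiyama addition to the open-chain oxocarbenium ion) by adding 13 only after 11 is consumed. The silyl group leaves as the fluorosilane, so both hydroxyl groups are free after aqueous work-up.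

Step 10
Reactants: 16 benzyl [octa-O-benzyl-epicatechin-(4β→8)-epicatechin-4β-yl]acetate
Product: 17 epicatechin-(4β→8)-epicatechin-4β-ylacetic acid (target)
Conditions: H2 (1 atm), Pd(OH)2/C, THF/MeOH/H2O, rt
Reagents that add atoms: none
Why: Hydrogenolysis removes the eight benzyl ethers and the benzyl ester in one operation, while the C4–C8 interflavan bond and the benzylic C2–O1 bonds of flavans are known to survive these neutral conditions and no stereocentre is affected.

**Compound list**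

1 | (−)-epicatechin, (2R,3R)-2-(3,4-dihydroxyphenyl)chroman-3,5,7-triol | C1c2c(O)cc(O)cc2O[C@H](c2ccc(O)c(O)c2)[C@@H]1O | starting material

2 | 5,7,3′,4′-tetra-O-benzyl-(−)-epicatechin (2R,3R) | C1c2c(OCc3ccccc3)cc(OCc3ccccc3)cc2O[C@H](c2ccc(OCc3ccccc3)c(OCc3ccccc3)c2)[C@@H]1O | intermediate

3 | 4β-(2-ethoxyethoxy)-5,7,3′,4′-tetra-O-benzylepicatechin (2R,3R; 4-alkoxy group trans to 3-OH) | CCOCCO[C@H]1c2c(OCc3ccccc3)cc(OCc3ccccc3)cc2O[C@H](c2ccc(OCc3ccccc3)c(OCc3ccccc3)c2)[C@@H]1O | intermediate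

4 | 3,5-bis(benzyloxy)phenol | Oc1cc(OCc2ccccc2)cc(OCc2ccccc2)c1 | starting material

5 | 4β-[2,4-bis(benzyloxy)-6-hydroxyphenyl]-5,7,3′,4′-tetra-O-benzylepicatechin (2R,3R; aryl group at C4 trans to 3-OH) | Oc1cc(OCc2ccccc2)cc(OCc2ccccc2)c1[C@H]1c2c(OCc3ccccc3)cc(OCc3ccccc3)cc2O[C@H](c2ccc(OCc3ccccc3)c(OCc3ccccc3)c2)[C@@H]1O | intermediate

6 | 1,2-bis(benzyloxy)-4-bromobenzene | Brc1ccc(OCc2ccccc2)c(OCc2ccccc2)c1 | starting material

7 | 3,3-diethoxyprop-1-yne | C#CC(OCC)OCC | starting material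

8 | 1,2-bis(benzyloxy)-4-(3,3-diethoxyprop-1-yn-1-yl)benzene | CCOC(OCC)C#Cc1ccc(OCc2ccccc2)c(OCc2ccccc2)c1 | intermediate

9 | (Z)-1,2-bis(benzyloxy)-4-(3,3-diethoxyprop-1-en-1-yl)benzene | CCOC(OCC)/C=C\c1ccc(OCc2ccccc2)c(OCc2ccccc2)c1 | intermediate

10 | (2S,3S)-2-[3,4-bis(benzyloxy)phenyl]-3-(diethoxymethyl)oxirane (cis) | CCOC(OCC)[C@H]1O[C@H]1c1ccc(OCc2ccccc2)c(OCc2ccccc2)c1 | intermediate

11 | (1R,2S)-1-[3,4-bis(benzyloxy)phenyl]-1-{3,5-bis(benzyloxy)-2-[5,7,3′,4′-tetra-O-benzylepicatechin-4β-yl]phenoxy}-3,3-diethoxypropan-2-ol | CCOC(OCC)[C@@H](O)[C@@H](c1ccc(OCc2ccccc2)c(OCc2ccccc2)c1)Oc1cc(OCc2ccccc2)cc(OCc2ccccc2)c1[C@H]1c2c(OCc3ccccc3)cc(OCc3ccccc3)cc2O[C@H](c2ccc(OCc3ccccc3)c(OCc3ccccc3)c2)[C@@H]1O | intermediate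

12 | benzyl acetate | CC(=O)OCc1ccccc1 | starting material

13 | [1-(benzyloxy)ethenyl]oxy(tert-butyl)dimethylsilane | C=C(OCc1ccccc1)O[Si](C)(C)C(C)(C)C | intermediate

14 | 5,7,3′,4′-tetra-O-benzylepicatechin-(4β→8)-5,7,3′,4′-tetra-O-benzyl-4-ethoxyepicatechin (lower C4 as a mixture of epimers; not isolated) | CCOC1c2c(OCc3ccccc3)cc(OCc3ccccc3)c([C@H]3c4c(OCc5ccccc5)cc(OCc5ccccc5)cc4O[C@H](c4ccc(OCc5ccccc5)c(OCc5ccccc5)c4)[C@@H]3O)c2O[C@H](c2ccc(OCc3ccccc3)c(OCc3ccccc3)c2)[C@@H]1O | intermediate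

15 | lower-unit flavan-4-yl cation derived from 14, as its ethoxytrifluoroborate ion pair (not isolated) | CCO[B-](F)(F)F.[CH+]1c2c(OCc3ccccc3)cc(OCc3ccccc3)c([C@H]3c4c(OCc5ccccc5)cc(OCc5ccccc5)cc4O[C@H](c4ccc(OCc5ccccc5)c(OCc5ccccc5)c4)[C@@H]3O)c2O[C@H](c2ccc(OCc3ccccc3)c(OCc3ccccc3)c2)[C@@H]1O | intermediate

16 | benzyl [5,7,3′,4′-tetra-O-benzylepicatechin-(4β→8)-5,7,3′,4′-tetra-O-benzylepicatechin-4β-yl]acetate (both units 2,3-cis-3,4-trans) | O=C(OCc1ccccc1)C[C@H]1c2c(OCc3ccccc3)cc(OCc3ccccc3)c([C@H]3c4c(OCc5ccccc5)cc(OCc5ccccc5)cc4O[C@H](c4ccc(OCc5ccccc5)c(OCc5ccccc5)c4)[C@@H]3O)c2O[C@H](c2ccc(OCc3ccccc3)c(OCc3ccccc3)c2)[C@@H]1O | intermediate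

17 | epicatechin-(4β→8)-epicatechin-4β-ylacetic acid (lower unit 2R,3R,4S; upper unit 2R,3R,4R) | O=C(O)C[C@H]1c2c(O)cc(O)c([C@H]3c4c(O)cc(O)cc4O[C@H](c4ccc(O)c(O)c4)[C@@H]3O)c2O[C@H](c2ccc(O)c(O)c2)[C@@H]1O | target

**Step count.** Total: 10 steps. Longest linear sequence: 6 steps (1, 2, 3, 7, 9, 10; the branch 4, 5, 6, 7, 9, 10 is equally long).

**Steps most likely to fail**

Step 9 (key step). The cation 15 may be consumed before 13 is present (alkylation by the free C8 position of ring A of the upper unit of a second molecule, or loss of H3 toward the enol of the 3-ketone). If 13 is added too early, Mukaiyama addition to the open-chain oxocarbenium ion may outrun ring closure. The fallback sets out from 11 and comes back at 17. BF3·OEt2 is used with allyltrimethylsilane present from the beginning; this nucleophile is too weak to compete with the tethered arene for the open-chain oxocarbenium ion but traps the flavan-4-yl cation as it forms, a known reaction of 4-alkoxyflavans, and should give the 4β-allyl compound F1. Lemieux–Johnson cleavage (OsO4 cat., NaIO4, 2,6-lutidine, dioxane/H2O) gives the aldehyde F2, Pinnick oxidation (NaClO2, NaH2PO4, 2-methyl-2-butene) gives the octabenzyl acid F3, and hydrogenolysis as in step 10 gives 17.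

Step 7. The substitution may be slow because the phenoxide is hindered, the phenoxide may attack the other oxirane carbon, and partial ionisation of the electron-rich benzylic C–O bond may erode the configuration at C2. The fallback sets out from 6 and 5 and comes back at 16. The Grignard reagent from 6 (Mg, THF) adds to (R)-2,3-O-isopropylideneglyceraldehyde with Felkin–Anh (anti) selectivity to give the anti alcohol F4. Mitsunobu etherification of 5 with F4 (PPh3, DIAD, toluene) inverts the carbinol centre and gives the ether acetonide F5. Mild acetonide hydrolysis (aq. AcOH) gives the diol F6, and TEMPO/PhI(OAc)2 oxidises only the primary alcohol to the α-hydroxy aldehyde F7. With BF3·OEt2, F7 undergoes the same Friedel–Crafts closure to the flavan-3,4-diol F8 (not isolated), which ionises and is trapped by 13 as in step 9 to give 16.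

Step 6. Enantioselection may be incomplete, the cis geometry may leak to trans through the benzylic radical intermediate, and the electron-rich aryl oxirane may decompose on acid contact. The fallback sets out from 6 and comes back at 16. Sonogashira coupling of 6 with propargyl alcohol gives the propargylic alcohol F9, and Lindlar semihydrogenation gives the (Z)-allylic alcohol F10. Katsuki–Sharpless epoxidation (Ti(OiPr)4, D-(−)-diethyl tartrate, tBuOOH), which is concerted and therefore stereospecific, gives the cis-epoxy alcohol F11. Opening of F11 with the phenoxide of 5 under the conditions of step 7 gives the diol F6 of the preceding fallback, which goes on through F7 and F8 to 16.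

**Further compounds**

F1 | step 9 | 5,7,3′,4′-tetra-O-benzylepicatechin-(4β→8)-4β-allyl-5,7,3′,4′-tetra-O-benzylepicatechin | C=CC[C@H]1c2c(OCc3ccccc3)cc(OCc3ccccc3)c([C@H]3c4c(OCc5ccccc5)cc(OCc5ccccc5)cc4O[C@H](c4ccc(OCc5ccccc5)c(OCc5ccccc5)c4)[C@@H]3O)c2O[C@H](c2ccc(OCc3ccccc3)c(OCc3ccccc3)c2)[C@@H]1O
F2 | step 9 | [octa-O-benzyl-epicatechin-(4β→8)-epicatechin-4β-yl]acetaldehyde | O=CC[C@H]1c2c(OCc3ccccc3)cc(OCc3ccccc3)c([C@H]3c4c(OCc5ccccc5)cc(OCc5ccccc5)cc4O[C@H](c4ccc(OCc5ccccc5)c(OCc5ccccc5)c4)[C@@H]3O)c2O[C@H](c2ccc(OCc3ccccc3)c(OCc3ccccc3)c2)[C@@H]1O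
F3 | step 9 | [octa-O-benzyl-epicatechin-(4β→8)-epicatechin-4β-yl]acetic acid | O=C(O)C[C@H]1c2c(OCc3ccccc3)cc(OCc3ccccc3)c([C@H]3c4c(OCc5ccccc5)cc(OCc5ccccc5)cc4O[C@H](c4ccc(OCc5ccccc5)c(OCc5ccccc5)c4)[C@@H]3O)c2O[C@H](c2ccc(OCc3ccccc3)c(OCc3ccccc3)c2)[C@@H]1O
F4 | step 7 | (S)-[3,4-bis(benzyloxy)phenyl][(4R)-2,2-dimethyl-1,3-dioxolan-4-yl]methanol (anti) | O[C@@H](c1ccc(OCc2ccccc2)c(OCc2ccccc2)c1)[C@H]1COC(C)(C)O1
F5 | step 7 | Mitsunobu ether of 5 with F4: (R)-aryl[(4R)-2,2-dimethyl-1,3-dioxolan-4-yl]methyl ether of the phenol 5 | CC1(C)OC[C@@H](O1)[C@@H](c1ccc(OCc2ccccc2)c(OCc2ccccc2)c1)Oc1cc(OCc2ccccc2)cc(OCc2ccccc2)c1[C@H]1c2c(OCc3ccccc3)cc(OCc3ccccc3)cc2O[C@H](c2ccc(OCc3ccccc3)c(OCc3ccccc3)c2)[C@@H]1O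
F6 | step 7 | 3-[3,4-bis(benzyloxy)phenyl]-3-{3,5-bis(benzyloxy)-2-[5,7,3′,4′-tetra-O-benzylepicatechin-4β-yl]phenoxy}propane-1,2-diol (same configuration at both side-chain centres as in 11) | OC[C@@H](O)[C@@H](c1ccc(OCc2ccccc2)c(OCc2ccccc2)c1)Oc1cc(OCc2ccccc2)cc(OCc2ccccc2)c1[C@H]1c2c(OCc3ccccc3)cc(OCc3ccccc3)cc2O[C@H](c2ccc(OCc3ccccc3)c(OCc3ccccc3)c2)[C@@H]1O
F7 | step 7 | 3-[3,4-bis(benzyloxy)phenyl]-3-{3,5-bis(benzyloxy)-2-[5,7,3′,4′-tetra-O-benzylepicatechin-4β-yl]phenoxy}-2-hydroxypropanal | O=C[C@@H](O)[C@@H](c1ccc(OCc2ccccc2)c(OCc2ccccc2)c1)Oc1cc(OCc2ccccc2)cc(OCc2ccccc2)c1[C@H]1c2c(OCc3ccccc3)cc(OCc3ccccc3)cc2O[C@H](c2ccc(OCc3ccccc3)c(OCc3ccccc3)c2)[C@@H]1O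
F8 | step 7 | 5,7,3′,4′-tetra-O-benzylepicatechin-(4β→8)-5,7,3′,4′-tetra-O-benzyl-4-hydroxyepicatechin (lower C4 as a mixture of epimers) | OC1c2c(OCc3ccccc3)cc(OCc3ccccc3)c([C@H]3c4c(OCc5ccccc5)cc(OCc5ccccc5)cc4O[C@H](c4ccc(OCc5ccccc5)c(OCc5ccccc5)c4)[C@@H]3O)c2O[C@H](c2ccc(OCc3ccccc3)c(OCc3ccccc3)c2)[C@@H]1O
F9 | step 6 | 3-[3,4-bis(benzyloxy)phenyl]prop-2-yn-1-ol | OCC#Cc1ccc(OCc2ccccc2)c(OCc2ccccc2)c1
F10 | step 6 | (Z)-3-[3,4-bis(benzyloxy)phenyl]prop-2-en-1-ol | OC/C=C\c1ccc(OCc2ccccc2)c(OCc2ccccc2)c1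
F11 | step 6 | [(2R,3S)-3-[3,4-bis(benzyloxy)phenyl]oxiran-2-yl]methanol (cis) | OC[C@H]1O[C@H]1c1ccc(OCc2ccccc2)c(OCc2ccccc2)c1
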